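**Plan**

Numbering used throughout: lactone O1, C2 (C=O), C3 (carbinol carbon), C4, C5 (OCH2); C7 is the benzylic CH2 on C3 and C7' the carbinol carbon on C4.
Retrosynthesis cuts, in this order: aryl–C7' (aryl Grignard on a C4 aldehyde, the carbinol being re-set through the ketone), C3–C7 (enolate benzylation), and finally C2–C3 together with O1–C5, which leaves CO2 and a carbamate of oxetan-3-ylmethanol.
The double cut rests on two features: C4 carries two oxygenated one-carbon arms (C5 of the lactone and C7'), which are the two CH2O carbons of a 3-substituted oxetane, and C3 is an O-bearing carbon that can be lithiated next to a carbamate and carboxylated.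
Forward: carbamate, then lithiation, CO2 capture and oxetane opening give the γ-lactone (the only ring that is built); the freed arm is oxidised and masked, the carbamate removed, C3 benzylated, the aryl ketone made at C7' and reduced, and the benzyl ethers removed.
Stereochemistry is relayed: (−)-sparteine sets C3; C3 steers the oxetane opening and so sets C4; C4 then steers the benzylation that makes C3 quaternary; the C3 hydroxyl, through a zinc chelate, steers hydride to C7'.

Key step: step 2

Remark: 2 (CbyCl) is taken as a purchasable reagent; the atom numbering defined in the plan is used for every intermediate, whatever its systematic locants.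

**Step 1**
Reactants: 1 oxetan-3-ylmethanol; 2 2,2,4,4-tetramethyl-1,3-oxazolidine-3-carbonyl chloride (CbyCl)
Product: 3 oxetan-3-ylmethyl 2,2,4,4-tetramethyl-1,3-oxazolidine-3-carboxylate
Conditions: NaH, THF, 0 °C to reflux
Reagents that add atoms: none
Why: Carbamate formation by acylation of the sodium alkoxide with the carbamoyl chloride (addition–elimination), under which the oxetane is inert; no stereocenter is formed.

**Step 2**
Reactants: 3 oxetan-3-ylmethyl 2,2,4,4-tetramethyl-1,3-oxazolidine-3-carboxylate; 4 carbon dioxide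
Product: 7 (3R,4S)-4-(hydroxymethyl)-2-oxotetrahydrofuran-3-yl 2,2,4,4-tetramethyl-1,3-oxazolidine-3-carboxylate, via lithiated carbamate 5 (not isolated), via oxetanyl carboxylic acid 6 (not isolated)
Conditions: s-BuLi, (−)-sparteine, Et2O, −78 °C; CO2, −78 °C to rt; 2 M HCl, 0 °C; toluene, 60 °C
Reagents that add atoms: none
Why: s-BuLi/(−)-sparteine removes the pro-S hydrogen of the OCH2 group (sparteine-mediated asymmetric α-lithiation of an O-alkyl carbamate, directed by the carbamate C=O), and the configurationally stable organolithium 5 adds to CO2 with retention, which forms C2–C3 and fixes C3 as R. After acidification the free acid 6 protonates the oxetane oxygen internally and its carboxylate oxygen attacks one of the two oxetane CH2 groups (SN2, 5-exo-tet), which forms O1–C5, closes the γ-lactone and releases the other arm as the C7' hydroxymethyl group. The closest known reaction types are the sparteine-mediated lithiation–carboxylation of alkyl carbamates to O-protected α-hydroxy acids and the isomerisation of (oxetan-3-yl)acetic acids to β-hydroxymethyl γ-lactones. C3 is under reagent control (the chiral diamine), whereas C4 becomes a stereocenter only in the ring opening, where the two oxetane CH2 groups are diastereotopic and the transition state that keeps the remaining CH2O arm anti to the bulky carbamate on C3 should lead to the 3,4-trans lactone 7. The step needs α-lithiation without attack on the oxetane, secured by the proximity effect of the carbamate and by the inertness of unactivated oxetanes to organolithiums at −78 °C, and it needs carboxylate attack at a CH2 carbon, secured by the unsubstituted, symmetrical oxetane. Any cis isomer is to be removed by chromatography here or at 11, because it would lead into the enantiomeric series.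

**Step 3**
Reactants: 7 (3R,4S)-4-(hydroxymethyl)-2-oxotetrahydrofuran-3-yl 2,2,4,4-tetramethyl-1,3-oxazolidine-3-carboxylate
Product: 8 (3R,4S)-4-formyl-2-oxotetrahydrofuran-3-yl 2,2,4,4-tetramethyl-1,3-oxazolidine-3-carboxylate
Conditions: Dess–Martin periodinane, CH2Cl2, 0 °C to rt
Reagents that add atoms: none
Why: Dess–Martin oxidation of the primary alcohol under non-basic conditions should give the aldehyde without loss of the β-carbamate, and C4, now α to the aldehyde, already has the trans arrangement that is also the thermodynamically favoured one.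

**Step 4**
Reactants: 8 (3R,4S)-4-formyl-2-oxotetrahydrofuran-3-yl 2,2,4,4-tetramethyl-1,3-oxazolidine-3-carboxylate
Product: 11 (3R,4S)-4-(dimethoxymethyl)-3-hydroxydihydrofuran-2(3H)-one, via hydroxyalkyl carbamate acetal 9 (not isolated), via ring-opened dihydroxy acid 10 (not isolated)
Conditions: MeSO3H (cat.), MeOH, 50 °C; Ba(OH)2·8H2O, MeOH, reflux; dilute H2SO4 to pH 4, 0 °C; toluene, 40 °C
Reagents that add atoms: methanol, CO; water, O
Why: This is the two-stage cleavage for which the Cby carbamate is designed, in which acid methanolysis opens its N,O-acetal while turning the aldehyde into a base-stable dimethyl acetal that locks C4, base then lets the freed hydroxyl cyclise onto the carbamate carbonyl (oxazolidinone formation) to release the C3 oxygen, and the saponified lactone recloses on acidification through C5–OH, its only free γ-hydroxyl, so that C4 cannot scramble.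

**Step 5**
Reactants: 12 [4-(benzyloxy)-3-methoxyphenyl]methanol
Product: 13 1-(benzyloxy)-4-(bromomethyl)-2-methoxybenzene
Conditions: PBr3, Et2O, 0 °C
Reagents that add atoms: phosphorus tribromide, BrP(Br)Br
Why: Conversion of a benzylic alcohol into the bromide with PBr3 (SN2 on the alkyl phosphite), the electron-rich bromide being used without storage.

**Step 6**
Reactants: 11 (3R,4S)-4-(dimethoxymethyl)-3-hydroxydihydrofuran-2(3H)-one; 13 1-(benzyloxy)-4-(bromomethyl)-2-methoxybenzene
Product: 14 (3S,4S)-3-[4-(benzyloxy)-3-methoxybenzyl]-4-(dimethoxymethyl)-3-hydroxydihydrofuran-2(3H)-one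
Conditions: LiN(SiMe3)2 (2.2 equiv), THF–DMPU, −78 °C; 13, −78 to −40 °C; H2O
Reagents that add atoms: none
Why: Alkylation of the dilithium enediolate of an α-hydroxy lactone (Fráter–Seebach-type dianion alkylation), in which C3 is planar so that its earlier configuration no longer matters, and the benzyl bromide should approach anti to the dimethoxymethyl group on C4, placing the benzyl group trans and the hydroxyl cis to the C4 arm (3S).

**Step 7**
Reactants: 14 (3S,4S)-3-[4-(benzyloxy)-3-methoxybenzyl]-4-(dimethoxymethyl)-3-hydroxydihydrofuran-2(3H)-one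
Product: 15 (3S,4S)-4-[4-(benzyloxy)-3-methoxybenzyl]-4-hydroxy-5-oxotetrahydrofuran-3-carbaldehyde
Conditions: 1 M HCl, THF, 0 °C to rt
Reagents that add atoms: water, O
Why: Acid-catalysed acetal hydrolysis, to which the benzyl ethers, the lactone and the tertiary alcohol are stable, and in which C4, although α to the aldehyde, already has the favoured arrangement with the formyl group trans to the benzyl group.

**Step 8**
Reactants: 15 (3S,4S)-4-[4-(benzyloxy)-3-methoxybenzyl]-4-hydroxy-5-oxotetrahydrofuran-3-carbaldehyde; 16 1-(benzyloxy)-4-bromo-2-methoxybenzene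
Product: 18 (3S,4R)-3-[4-(benzyloxy)-3-methoxybenzyl]-4-{[4-(benzyloxy)-3-methoxyphenyl](hydroxy)methyl}-3-hydroxydihydrofuran-2(3H)-one (both configurations at C7'), via aryl Grignard reagent 17 (not isolated)
Conditions: 16, Mg, THF, rt; then 15, THF, −78 °C (17 in excess); H2O
Reagents that add atoms: none
Why: Grignard addition to the aldehyde, which at −78 °C is far faster than attack on the lactone, the first equivalent being spent on the tertiary hydroxyl, and both C7' epimers are carried on because C7' is made planar in step 9.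

**Step 9**
Reactants: 18 (3S,4R)-3-[4-(benzyloxy)-3-methoxybenzyl]-4-{[4-(benzyloxy)-3-methoxyphenyl](hydroxy)methyl}-3-hydroxydihydrofuran-2(3H)-one
Product: 19 (3S,4S)-4-[4-(benzyloxy)-3-methoxybenzoyl]-3-[4-(benzyloxy)-3-methoxybenzyl]-3-hydroxydihydrofuran-2(3H)-one
Conditions: Dess–Martin periodinane, CH2Cl2, 0 °C to rt
Reagents that add atoms: none
Why: Dess–Martin oxidation of the secondary benzylic alcohol, which converges both epimers on one aryl ketone, leaves the tertiary hydroxyl untouched and avoids the basic conditions that would invite retro-aldol cleavage of the β-hydroxy ketone.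

**Step 10**
Reactants: 19 (3S,4S)-4-[4-(benzyloxy)-3-methoxybenzoyl]-3-[4-(benzyloxy)-3-methoxybenzyl]-3-hydroxydihydrofuran-2(3H)-one
Product: 20 (3S,4R)-3-[4-(benzyloxy)-3-methoxybenzyl]-4-{(R)-[4-(benzyloxy)-3-methoxyphenyl](hydroxy)methyl}-3-hydroxydihydrofuran-2(3H)-one
Conditions: Zn(BH4)2, Et2O, −20 to 0 °C; H2O
Reagents that add atoms: none
Why: Chelation-controlled reduction of a β-hydroxy ketone (Cram chelate model), in which zinc bridges the C3 oxygen and the ketone oxygen in a six-membered chelate cis-fused to the lactone and external hydride should attack C7' from the convex face, anti to C5, to give the 7'R carbinol.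

**Step 11**
Reactants: 20 (3S,4R)-3-[4-(benzyloxy)-3-methoxybenzyl]-4-{(R)-[4-(benzyloxy)-3-methoxyphenyl](hydroxy)methyl}-3-hydroxydihydrofuran-2(3H)-one
Product: 21 (3S,4R)-3-hydroxy-3-(4-hydroxy-3-methoxybenzyl)-4-[(R)-hydroxy(4-hydroxy-3-methoxyphenyl)methyl]dihydrofuran-2(3H)-one (CNP0352022.1)
Conditions: H2 (1 atm), 10% Pd/C, EtOAc, rt
Reagents that add atoms: none
Why: Hydrogenolysis of the two aryl benzyl ethers over Pd/C in a neutral solvent, stopped after uptake of two equivalents of H2, should be faster than hydrogenolysis of the secondary benzylic hydroxyl and touches no stereocenter.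

**Compound list**

1 | oxetan-3-ylmethanol | OCC1COC1 | starting material
2 | 2,2,4,4-tetramethyl-1,3-oxazolidine-3-carbonyl chloride (CbyCl) | ClC(=O)N1C(C)(C)COC1(C)C | starting material
3 | oxetan-3-ylmethyl 2,2,4,4-tetramethyl-1,3-oxazolidine-3-carboxylate | O=C(OCC1COC1)N1C(C)(C)COC1(C)C | intermediate
4 | carbon dioxide | O=C=O | starting material
5 | (S)-[lithio(oxetan-3-yl)methyl] 2,2,4,4-tetramethyl-1,3-oxazolidine-3-carboxylate, as its (−)-sparteine complex | [Li][C@H](OC(=O)N1C(C)(C)COC1(C)C)C1COC1 | intermediate
6 | (R)-2-(oxetan-3-yl)-2-[(2,2,4,4-tetramethyl-1,3-oxazolidine-3-carbonyl)oxy]acetic acid | OC(=O)[C@H](OC(=O)N1C(C)(C)COC1(C)C)C1COC1 | intermediate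
7 | (3R,4S)-4-(hydroxymethyl)-2-oxotetrahydrofuran-3-yl 2,2,4,4-tetramethyl-1,3-oxazolidine-3-carboxylate | O=C1OC[C@H](CO)[C@H]1OC(=O)N2C(C)(C)COC2(C)C | intermediate
8 | (3R,4S)-4-formyl-2-oxotetrahydrofuran-3-yl 2,2,4,4-tetramethyl-1,3-oxazolidine-3-carboxylate | O=C1OC[C@H](C=O)[C@H]1OC(=O)N2C(C)(C)COC2(C)C | intermediate
9 | (3R,4S)-4-(dimethoxymethyl)-2-oxotetrahydrofuran-3-yl N-(1-hydroxy-2-methylpropan-2-yl)carbamate | O=C1OC[C@H](C(OC)OC)[C@H]1OC(=O)NC(C)(C)CO | intermediate
10 | (2R,3S)-3-(dimethoxymethyl)-2,4-dihydroxybutanoic acid (present as its barium salt) | OC[C@H](C(OC)OC)[C@@H](O)C(O)=O | intermediate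
11 | (3R,4S)-4-(dimethoxymethyl)-3-hydroxydihydrofuran-2(3H)-one | O=C1OC[C@H](C(OC)OC)[C@H]1O | intermediate
12 | [4-(benzyloxy)-3-methoxyphenyl]methanol | OCc1ccc(OCc2ccccc2)c(OC)c1 | starting material
13 | 1-(benzyloxy)-4-(bromomethyl)-2-methoxybenzene | BrCc1ccc(OCc2ccccc2)c(OC)c1 | intermediate
14 | (3S,4S)-3-[4-(benzyloxy)-3-methoxybenzyl]-4-(dimethoxymethyl)-3-hydroxydihydrofuran-2(3H)-one | O=C1OC[C@H](C(OC)OC)[C@@]1(O)Cc1ccc(OCc2ccccc2)c(OC)c1 | intermediate
15 | (3S,4S)-4-[4-(benzyloxy)-3-methoxybenzyl]-4-hydroxy-5-oxotetrahydrofuran-3-carbaldehyde | O=C1OC[C@H](C=O)[C@@]1(O)Cc1ccc(OCc2ccccc2)c(OC)c1 | intermediate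
16 | 1-(benzyloxy)-4-bromo-2-methoxybenzene | COc1cc(Br)ccc1OCc1ccccc1 | starting material
17 | [4-(benzyloxy)-3-methoxyphenyl]magnesium bromide | COc1cc([Mg]Br)ccc1OCc1ccccc1 | intermediate
18 | (3S,4R)-3-[4-(benzyloxy)-3-methoxybenzyl]-4-{[4-(benzyloxy)-3-methoxyphenyl](hydroxy)methyl}-3-hydroxydihydrofuran-2(3H)-one, both configurations at C7' | O=C1OC[C@H](C(O)c2ccc(OCc3ccccc3)c(OC)c2)[C@@]1(O)Cc1ccc(OCc2ccccc2)c(OC)c1 | intermediate
19 | (3S,4S)-4-[4-(benzyloxy)-3-methoxybenzoyl]-3-[4-(benzyloxy)-3-methoxybenzyl]-3-hydroxydihydrofuran-2(3H)-one | O=C1OC[C@H](C(=O)c2ccc(OCc3ccccc3)c(OC)c2)[C@@]1(O)Cc1ccc(OCc2ccccc2)c(OC)c1 | intermediate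
20 | (3S,4R)-3-[4-(benzyloxy)-3-methoxybenzyl]-4-{(R)-[4-(benzyloxy)-3-methoxyphenyl](hydroxy)methyl}-3-hydroxydihydrofuran-2(3H)-one | COc1cc(C[C@@]2(O)C(=O)OC[C@@H]2[C@@H](O)c2ccc(OCc3ccccc3)c(OC)c2)ccc1OCc1ccccc1 | intermediate
21 | (3S,4R)-3-hydroxy-3-(4-hydroxy-3-methoxybenzyl)-4-[(R)-hydroxy(4-hydroxy-3-methoxyphenyl)methyl]dihydrofuran-2(3H)-one (CNP0352022.1) | COc1cc(C[C@@]2(O)C(=O)OC[C@@H]2[C@@H](O)c2ccc(O)c(OC)c2)ccc1O | target

**Count and risks**

Total step count: 11. Longest linear sequence: 10 steps (steps 1–4 and 6–11); step 5 is a one-step side branch.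

Steps most likely to fail:

Step 2. The lithiated carbamate may attack its own oxetane before CO2 is taken up, or the ring opening may discriminate poorly between the two oxetane CH2 groups. The fallback sets out from 2 and comes back at 7, and gives up the oxetane as latent electrophile. The commercial acetonide (2,2-dimethyl-1,3-dioxan-5-yl)methanol F1 is acylated with 2 (NaH, THF) to (2,2-dimethyl-1,3-dioxan-5-yl)methyl 2,2,4,4-tetramethyl-1,3-oxazolidine-3-carboxylate F2. This is lithiated and carboxylated exactly as in step 2 (s-BuLi, (−)-sparteine, then CO2) to (R)-2-(2,2-dimethyl-1,3-dioxan-5-yl)-2-[(2,2,4,4-tetramethyl-1,3-oxazolidine-3-carbonyl)oxy]acetic acid F3. Aqueous acetic acid removes the acetonide, the diol acid lactonises, and camphorsulfonic acid in toluene should equilibrate the two hydroxymethyl arms by translactonisation towards the trans lactone 7.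

Step 6. Double deprotonation may be incomplete, with proton transfer between enediolate and product, or facial selectivity at the planar C3 may be eroded. The fallback sets out from 11 and comes back at 14, and replaces the dianion by a protected monoenolate. The secondary hydroxyl is silylated (t-BuMe2SiCl, imidazole, DMF) to (3R,4S)-3-[(tert-butyldimethylsilyl)oxy]-4-(dimethoxymethyl)dihydrofuran-2(3H)-one F4. Its lithium enolate (LiN(i-Pr)2, THF, −78 °C) is benzylated with 13, again anti to the C4 arm, to (3S,4S)-3-[4-(benzyloxy)-3-methoxybenzyl]-3-[(tert-butyldimethylsilyl)oxy]-4-(dimethoxymethyl)dihydrofuran-2(3H)-one F5. Bu4NF buffered with acetic acid then frees the tertiary hydroxyl to give 14.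

Step 10. A non-chelated (Felkin–Anh) pathway may compete with the zinc chelate and lower the facial selectivity at C7'. The fallback sets out from 19 and comes back at 20, and replaces substrate control by reagent control: CBS reduction with the appropriate enantiomer of 2-methyl-CBS-oxazaborolidine and BH3·SMe2 in THF, the aryl group acting as the larger ketone substituent, should deliver the 7'R carbinol. It makes no compound outside the list (F0).

**Further compounds**

F1 | step 2 | (2,2-dimethyl-1,3-dioxan-5-yl)methanol | CC1(C)OCC(CO)CO1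
F2 | step 2 | (2,2-dimethyl-1,3-dioxan-5-yl)methyl 2,2,4,4-tetramethyl-1,3-oxazolidine-3-carboxylate | CC1(C)OCC(COC(=O)N2C(C)(C)COC2(C)C)CO1
F3 | step 2 | (R)-2-(2,2-dimethyl-1,3-dioxan-5-yl)-2-[(2,2,4,4-tetramethyl-1,3-oxazolidine-3-carbonyl)oxy]acetic acid | OC(=O)[C@H](OC(=O)N1C(C)(C)COC1(C)C)C1COC(C)(C)OC1
F4 | step 6 | (3R,4S)-3-[(tert-butyldimethylsilyl)oxy]-4-(dimethoxymethyl)dihydrofuran-2(3H)-one | O=C1OC[C@H](C(OC)OC)[C@H]1O[Si](C)(C)C(C)(C)C
F5 | step 6 | (3S,4S)-3-[4-(benzyloxy)-3-methoxybenzyl]-3-[(tert-butyldimethylsilyl)oxy]-4-(dimethoxymethyl)dihydrofuran-2(3H)-one | O=C1OC[C@H](C(OC)OC)[C@@]1(O[Si](C)(C)C(C)(C)C)Cc1ccc(OCc2ccccc2)c(OC)c1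
F0 | step 10 | none | none
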